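Cuts, in retrosynthetic order: C3=C4 (metathesis), O7–C19 (lactone), C6–C7 (chloroallylation), C8–C9 (aldol), C2–C3 (vinyl addition), then C10–C11 and C1–C14 together (Diels–Alder).
Enabling feature: ring A (C1, C10, C11, C12, C13, C14) holds three contiguous stereocentres, quaternary C1 (C15 methyl), C10 and C11 (C20 methyl). They lie directly beside the C12 oxygen and the C13=C14 olefin. This is the retron of a 2-silyloxydiene adding to an E α-methyl enal whose formyl and ester carbons become C2 and C9.
Forward order of rings: ring A (step 2), butanolide C7–C8–C17–C19–O (step 22), ten-membered carbocycle C1–C10 last (step 24). C7/C8/C17–C19 come from (R)-β-methylbutyrolactone, C4–C6/C16 from propargyl alcohol.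
Stereochemistry: C1/C10/C11 come from the catalyst, the E-olefin and the ester-endo approach. C2 and C7 are set by Felkin–Anh additions, C12 by α-face hydride then Mitsunobu inversion. C17 comes from the chiral pool and is relayed to C8 through the enolate face. C9 is set by chelate/Felkin hydride delivery, C6 by a chair anti transition state, and 3Z by ring strain.

Key step: step 2

Convention: briarane numbering of the target is used for every intermediate; β is the face of the C15 methyl. Unless stated otherwise, a stereocentre has the configuration it has in 37 (1S,2S,6S,7R,8R,9S,10S,11R,12R,17R; 3Z).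
Assumption: the (R)-prolinol-derived oxazaborolidinium ion is taken to leave the Si face of C1 of bound 4 open; should the sense of induction be the opposite, its commercial enantiomer is the catalyst meant.

Step 1
Reactants: 1 pent-1-en-3-one; 2 tert-butyldimethylsilyl triflate
Product: 3 (Z)-3-(tert-butyldimethylsilyloxy)penta-1,3-diene
Conditions: TBSOTf, Et3N, Et2O, 0 °C
Reagents that add atoms: tert-butyldimethylsilyl triflate (2), CC(C)(C)[Si](C)(C)OS(=O)(=O)C(F)(F)F
Why: Soft enolisation and O-silylation of an ethyl ketone with a silyl triflate and a tertiary amine gives the cross-conjugated silyl enol ether, and the Z isomer (methyl cis to OSi, trans to vinyl) should prevail because it avoids allylic strain between methyl and vinyl.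

Step 2
Reactants: 3 (Z)-3-(tert-butyldimethylsilyloxy)penta-1,3-diene; 4 ethyl (E)-3-methyl-4-oxobut-2-enoate
Product: 5 ethyl (1S,2R,6S)-3-(tert-butyldimethylsilyloxy)-6-formyl-2,6-dimethylcyclohex-3-ene-1-carboxylate (ring A: C2 formyl α; C15 methyl, C9 ester and C20 methyl β)
Conditions: (R)-diphenylprolinol o-tolylboronate oxazaborolidine (20 mol%), Tf2NH (18 mol%), CH2Cl2, −78 °C
Reagents that add atoms: none
Why: The reaction is a concerted but asynchronous [4+2] cycloaddition: the oxazaborolidinium ion binds the formyl oxygen of 4, lowers the LUMO and makes C10 the most electrophilic carbon, so the enol-ether terminus C11 of 3 bonds there first and the CH2 terminus C14 closes onto the future quaternary C1. The closest known chemistry is the cationic oxazaborolidine-catalysed Diels–Alder reaction of α-substituted enals with 2-silyloxydienes. Ring A closes suprafacially on both partners, C10–C11 and C1–C14 forming on one face of each π system. The trans relation of formyl (C1) and ester (C10) is copied from the E-olefin of 4, the cis relation of ester and C11 methyl comes from the ester-endo/formyl-exo transition state acting on the outward-pointing methyl of the Z-enol ether, and the absolute configuration (attack on the Si face of C1) is set by the catalyst aryl group that covers the other face. The step needs regio-, endo/exo- and facial selectivity: the first is secured by matched polarisation (silyloxy donor para to formyl) and by sterics (CH2 goes to the quaternary carbon), the second by the α-methyl group, which disfavours formyl-endo and is reinforced by secondary overlap of the ester, and the third by the catalyst.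

Step 3
Reactants: 5 ring-A aldehyde ester; 6 vinylmagnesium bromide
Product: 7 ethyl (1S,2R,6S)-3-(tert-butyldimethylsilyloxy)-6-[(1S)-1-hydroxyprop-2-enyl]-2,6-dimethylcyclohex-3-ene-1-carboxylate (2S carbinol, C3=CH2 attached)
Conditions: CH2=CHMgBr, THF, −78 °C; aq. quench
Reagents that add atoms: vinylmagnesium bromide (6), C=C[Mg]Br
Why: Grignard 1,2-addition to the neopentyl aldehyde outruns attack on the hindered ester at low temperature, and Felkin–Anh control (C10 large and anti to the nucleophile, C14H2 medium, CH3 small) should favour the 2S carbinol.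

Step 4
Reactants: 7 C2 allylic alcohol
Product: 8 2-O-triethylsilyl ether of 7
Conditions: TESOTf, 2,6-lutidine, CH2Cl2, −78 °C
Reagents that add atoms: triethylsilyl triflate, CC[Si](CC)(CC)OS(=O)(=O)C(F)(F)F
Why: Silyl triflate/lutidine silylation of a hindered secondary alcohol is standard, and the enol silane is stable to the very conditions under which such ethers are made.

Step 5
Reactants: 8 2-O-TES enol silane
Product: 9 ethyl (1S,2R,6S)-2,6-dimethyl-3-oxo-6-[(1S)-1-(triethylsilyloxy)prop-2-enyl]cyclohex-4-ene-1-carboxylate (12-oxo, C13=C14)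
Conditions: Pd(OAc)2 (1.1 equiv), MeCN, rt
Reagents that add atoms: none
Why: In this Saegusa–Ito oxidation the palladium enolate bound at C13 finds its only β-hydrogens on C14, so the C13=C14 enone is the single regiochemical outcome, and the neutral medium spares the epimerisable C11.

Step 6
Reactants: 9 ring-A enone
Product: 10 12β-allylic alcohol (12S, epimeric with the target at C12 only)
Conditions: NaBH4, CeCl3·7H2O, MeOH, −78 °C
Reagents that add atoms: none
Why: In this Luche 1,2-reduction the favoured half-chair places the C9 ester axial on the β face, 1,3 to C12, so hydride should arrive from the α face, and any 12α epimer formed is 12 itself and simply joins at step 9.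

Step 7
Reactants: 10 12β-allylic alcohol
Product: 11 12α-(4-nitrobenzoate) (12R)
Conditions: 4-O2NC6H4CO2H, PPh3, DIAD, toluene, 0 °C to rt
Reagents that add atoms: 4-nitrobenzoic acid, O=C(O)c1ccc(cc1)[N+](=O)[O-]
Why: Mitsunobu inversion displaces the pseudoaxial alkoxyphosphonium group by SN2 attack from the open α face, while SN2' attack at C14 is blocked by the adjacent quaternary C1.

Step 8
Reactants: 11 12α-(4-nitrobenzoate)
Product: 12 12α-allylic alcohol (12R)
Conditions: K2CO3 (cat.), EtOH, rt
Reagents that add atoms: none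
Why: Base-catalysed transesterification removes the activated aryl ester while the flanked C9 ethyl ester stays intact, and ethanol as solvent rules out ester scrambling.

Step 9
Reactants: 12 12α-allylic alcohol
Product: 13 12-O-triisopropylsilyl ether of 12
Conditions: TIPSOTf, 2,6-lutidine, CH2Cl2, 0 °C
Reagents that add atoms: triisopropylsilyl triflate, CC(C)[Si](OS(=O)(=O)C(F)(F)F)(C(C)C)C(C)C
Why: Standard silylation installs on O12 a group markedly more robust than TES, so that O2, O8 and O9 can later be freed without touching O12.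

Step 10
Reactants: 13 fully protected ring-A ester
Product: 14 C9 primary alcohol
Conditions: DIBAL-H (2.5 equiv), CH2Cl2, −78 °C to 0 °C
Reagents that add atoms: none
Why: Hydride reduction of the only carbonyl group left takes the ester to the primary alcohol, and silyl ethers and olefins are inert to DIBAL-H.

Step 11
Reactants: 14 C9 primary alcohol
Product: 15 C9 aldehyde
Conditions: Dess–Martin periodinane, CH2Cl2, rt
Reagents that add atoms: none
Why: Dess–Martin oxidation works on hindered primary alcohols and is non-basic, so the α-stereocentre C10 should not epimerise.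

Step 12
Reactants: 16 (R)-4-methyldihydrofuran-2(3H)-one
Product: 18 (3R,4S)-3-hydroxy-4-methyldihydrofuran-2(3H)-one, via potassium lactone enolate 17 (not isolated)
Conditions: KHMDS, THF, −78 °C; 2-(phenylsulfonyl)-3-phenyloxaziridine; AcOH quench
Reagents that add atoms: 2-(phenylsulfonyl)-3-phenyloxaziridine, O=S(=O)(N1OC1c1ccccc1)c1ccccc1
Why: Davis enolate hydroxylation transfers oxygen to the face anti to the methyl group (trans product), and this new centre (future C8) is flattened again in step 14, so its purity is not critical.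

Step 13
Reactants: 18 hydroxy lactone
Product: 19 (3R,4S)-4-methyl-3-(triethylsilyloxy)dihydrofuran-2(3H)-one
Conditions: TESCl, imidazole, DMF, rt
Reagents that add atoms: triethylsilyl chloride, CC[Si](Cl)(CC)CC
Why: Routine silylation of a secondary alcohol gives an α-silyloxy lactone with no β-leaving group, so that it can be enolised cleanly.

Step 14
Reactants: 19 silyloxy lactone; 15 C9 aldehyde
Product: 21 C8–C9 aldol adduct (C9 epimers; on the lactone ring C9 trans and O8-TES cis to the C17 methyl), via lithium silyloxy-lactone enolate 20 (not isolated)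
Conditions: LDA, THF, −78 °C; then 15; AcOH quench at −78 °C
Reagents that add atoms: none
Why: In this lithium enolate aldol addition the cyclic enolate is attacked anti to the C17 methyl, which fixes quaternary C8, while the C9 configuration is left open for correction in steps 15 and 16, and the cold acidic quench forestalls retro-aldol and silyl migration.

Step 15
Reactants: 21 aldol adduct
Product: 22 C9 ketone (β-keto lactone with quaternary C8)
Conditions: Dess–Martin periodinane, CH2Cl2, rt
Reagents that add atoms: none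
Why: Dess–Martin oxidation merges both C9 epimers into one ketone, which cannot enolise towards the fully substituted C8 and is not exposed to base that could touch C10.

Step 16
Reactants: 22 C9 ketone
Product: 23 9S alcohol (O8/O9 syn along C10–C9–C8–C7)
Conditions: Zn(BH4)2, Et2O, −30 °C to 0 °C
Reagents that add atoms: none
Why: In this chelation-controlled reduction of a β-keto lactone, zinc bridges the C9 and C7 carbonyl oxygens and hydride enters anti to the C8 silyloxy group, which is also the Felkin–Anh face with respect to C10 (C1 anti), so both neighbours direct to the 9S carbinol.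

Step 17
Reactants: 23 9S alcohol
Product: 24 2,8,9-tris-O-TES 12-O-TIPS lactone (C7 carbonyl, C19H2–O)
Conditions: TESOTf, 2,6-lutidine, CH2Cl2, 0 °C to rt
Reagents that add atoms: triethylsilyl triflate, CC[Si](CC)(CC)OS(=O)(=O)C(F)(F)F
Why: The reactive silyl triflate silylates even this crowded secondary alcohol, and masking O9 keeps it from competing with O7 in the later lactonisation.

Step 18
Reactants: 24 protected lactone
Product: 25 C7 lactol (anomers)
Conditions: DIBAL-H (1.3 equiv), toluene, −78 °C
Reagents that add atoms: none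
Why: Partial reduction of a γ-lactone stops at the aluminium hemiacetal at low temperature, all the more so next to the quaternary C8.

Step 19
Reactants: 26 prop-2-yn-1-ol; 6 vinylmagnesium bromide
Product: 28 (2Z)-2-(chloromethylidene)but-3-en-1-ol, via cyclic alkenylmagnesium alkoxide 27 (not isolated)
Conditions: CH2=CHMgBr (3 equiv), CuI (10 mol%), THF, 0 °C to rt; then NCS, −30 °C to 0 °C
Reagents that add atoms: vinylmagnesium bromide (6), C=C[Mg]Br; N-chlorosuccinimide, O=C1CCC(=O)N1Cl
Why: Copper-catalysed anti-carbomagnesiation of a propargylic alcohol puts the vinyl group on the internal carbon and magnesium on the terminal carbon, chelated cis to CH2O, and electrophilic chlorination with retention gives the Z-chloride carrying C16, C5, C6 and C4.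

Step 20
Reactants: 28 chlorodienol
Product: 29 (1Z)-2-(bromomethyl)-1-chlorobuta-1,3-diene
Conditions: CBr4, PPh3, CH2Cl2, 0 °C
Reagents that add atoms: carbon tetrabromide, BrC(Br)(Br)Br
Why: The Appel reaction converts a primary allylic alcohol to the bromide under neutral conditions without touching the vinyl chloride or the diene.

Step 21
Reactants: 25 C7 lactol; 29 chloroallylic bromide
Product: 31 seco chlorohydrin diol (6S-Cl and 7R-OH anti; C5 bearing =C16H2 plus the C4 vinyl group; C19 primary alcohol; O2/O8/O9 TES; O12 TIPS), via chloroallylchromium(III) reagent 30 (not isolated)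
Conditions: CrCl2 (excess), 29 (excess), THF, rt
Reagents that add atoms: none
Why: In this Nozaki–Hiyama-type chromium(II) γ-chloroallylation, 29 is reduced to the hydroxyl-tolerant σ-allylchromium species 30 (Cr on C16), which adds through its chlorine-bearing γ-carbon to the hydroxy-aldehyde tautomer of 25 in a chair transition state with chlorine and the aldehyde residue equatorial (6,7-anti), while Felkin–Anh attack anti to the C8 silyloxy group and past the smaller C17 branch sets 7R.

Step 22
Reactants: 31 seco chlorohydrin diol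
Product: 33 silylated seco butanolide (C19 carbonyl, O–C7), via C19 lactol 32 (not isolated)
Conditions: TEMPO (20 mol%), PhI(OAc)2, CH2Cl2, rt
Reagents that add atoms: none
Why: Oxoammonium-mediated oxidative lactonisation of a 1,4-diol oxidises only the primary C19 alcohol, the aldehyde is trapped by the C7 hydroxyl as a five-membered lactol and oxidised on, and C17 keeps its methyl trans to C9, the more stable arrangement.

Step 23
Reactants: 33 silylated seco butanolide
Product: 34 seco 2,8,9-triol (12-O-TIPS kept)
Conditions: HF·pyridine, pyridine, THF, 0 °C to rt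
Reagents that add atoms: none
Why: Buffered fluoride desilylation cleaves TES ethers far faster than a secondary TIPS ether and leaves lactone, allylic chloride and diene untouched.

Step 24
Reactants: 34 seco triol
Product: 35 (3Z)-macrocyclic 2,8,9-triol (ten-membered ring closed, 12-O-TIPS)
Conditions: Hoveyda–Grubbs II (15 mol%), 1,4-benzoquinone (cat.), toluene (1 mM), 80 °C, Ar sparge
Reagents that add atoms: none
Why: In this diene–ene ring-closing metathesis only the two monosubstituted olefins react (C5=C16 and C13=C14 are too hindered), the free allylic 2-OH should accelerate metathesis at the neopentyl vinyl group, high dilution favours closure, and since a cis olefin is the less strained one in a ten-membered carbocycle, reversible metathesis should settle on 3Z.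

Step 25
Reactants: 35 macrocyclic triol
Product: 36 2,9-diacetate (8-OH free, 12-O-TIPS)
Conditions: Ac2O, pyridine, DMAP (cat.), CH2Cl2, rt
Reagents that add atoms: acetic anhydride, CC(=O)OC(C)=O
Why: DMAP-catalysed acetylation esterifies the two secondary alcohols, whereas the tertiary, fully flanked 8-OH is inert under these conditions and O12 is still masked.

Step 26
Reactants: 36 2,9-diacetate
Product: 37 target CNP0253247.1
Conditions: HF·pyridine (excess), THF, 0 °C to rt
Reagents that add atoms: none
Why: Acidic fluoride removes the last silyl group without base, so acetates, lactone and the secondary allylic chloride (deactivated towards ionisation by the neighbouring acyloxy carbon) should survive.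

Compound list
1 | pent-1-en-3-one | CCC(=O)C=C | starting material
2 | tert-butyldimethylsilyl triflate | CC(C)(C)[Si](C)(C)OS(=O)(=O)C(F)(F)F | starting material
3 | (Z)-3-(tert-butyldimethylsilyloxy)penta-1,3-diene | C=C/C(O[Si](C)(C)C(C)(C)C)=C/C | intermediate
4 | ethyl (E)-3-methyl-4-oxobut-2-enoate | CCOC(=O)/C=C(\C)C=O | starting material
5 | ethyl (1S,2R,6S)-3-(tert-butyldimethylsilyloxy)-6-formyl-2,6-dimethylcyclohex-3-ene-1-carboxylate | O=C[C@@]1(C)CC=C(O[Si](C)(C)C(C)(C)C)[C@H](C)[C@@H]1C(=O)OCC | intermediate
6 | vinylmagnesium bromide | C=C[Mg]Br | starting material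
7 | 2S vinyl carbinol of 5 | C=C[C@H](O)[C@@]1(C)CC=C(O[Si](C)(C)C(C)(C)C)[C@H](C)[C@@H]1C(=O)OCC | intermediate
8 | 2-O-TES ether of 7 | C=C[C@H](O[Si](CC)(CC)CC)[C@@]1(C)CC=C(O[Si](C)(C)C(C)(C)C)[C@H](C)[C@@H]1C(=O)OCC | intermediate
9 | ring-A enone (12-oxo, C13=C14) | C=C[C@H](O[Si](CC)(CC)CC)[C@@]1(C)C=CC(=O)[C@H](C)[C@@H]1C(=O)OCC | intermediate
10 | 12β-allylic alcohol (12S) | C=C[C@H](O[Si](CC)(CC)CC)[C@@]1(C)C=C[C@H](O)[C@H](C)[C@@H]1C(=O)OCC | intermediate
11 | 12α-(4-nitrobenzoate) (12R) | C=C[C@H](O[Si](CC)(CC)CC)[C@@]1(C)C=C[C@@H](OC(=O)c2ccc(cc2)[N+](=O)[O-])[C@H](C)[C@@H]1C(=O)OCC | intermediate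
12 | 12α-allylic alcohol (12R) | C=C[C@H](O[Si](CC)(CC)CC)[C@@]1(C)C=C[C@@H](O)[C@H](C)[C@@H]1C(=O)OCC | intermediate
13 | 12-O-TIPS, 2-O-TES ring-A ethyl ester | C=C[C@H](O[Si](CC)(CC)CC)[C@@]1(C)C=C[C@@H](O[Si](C(C)C)(C(C)C)C(C)C)[C@H](C)[C@@H]1C(=O)OCC | intermediate
14 | C9 primary alcohol | C=C[C@H](O[Si](CC)(CC)CC)[C@@]1(C)C=C[C@@H](O[Si](C(C)C)(C(C)C)C(C)C)[C@H](C)[C@@H]1CO | intermediate
15 | C9 aldehyde | C=C[C@H](O[Si](CC)(CC)CC)[C@@]1(C)C=C[C@@H](O[Si](C(C)C)(C(C)C)C(C)C)[C@H](C)[C@@H]1C=O | intermediate
16 | (R)-4-methyldihydrofuran-2(3H)-one | O=C1C[C@@H](C)CO1 | starting material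
17 | potassium enolate of 16 | [K+].[O-]C1=C[C@@H](C)CO1 | intermediate
18 | (3R,4S)-3-hydroxy-4-methyldihydrofuran-2(3H)-one | O[C@@H]1[C@@H](C)COC1=O | intermediate
19 | (3R,4S)-4-methyl-3-(triethylsilyloxy)dihydrofuran-2(3H)-one | CC[Si](CC)(CC)O[C@@H]1[C@@H](C)COC1=O | intermediate
20 | lithium enolate of 19 | [Li+].[O-]C1=C(O[Si](CC)(CC)CC)[C@@H](C)CO1 | intermediate
21 | C8–C9 aldol adduct (C9 epimers) | C=C[C@H](O[Si](CC)(CC)CC)[C@@]1(C)C=C[C@@H](O[Si](C(C)C)(C(C)C)C(C)C)[C@H](C)[C@@H]1C(O)[C@]2(O[Si](CC)(CC)CC)[C@@H](C)COC2=O | intermediate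
22 | C9 ketone | C=C[C@H](O[Si](CC)(CC)CC)[C@@]1(C)C=C[C@@H](O[Si](C(C)C)(C(C)C)C(C)C)[C@H](C)[C@@H]1C(=O)[C@]2(O[Si](CC)(CC)CC)[C@@H](C)COC2=O | intermediate
23 | 9S alcohol | C=C[C@H](O[Si](CC)(CC)CC)[C@@]1(C)C=C[C@@H](O[Si](C(C)C)(C(C)C)C(C)C)[C@H](C)[C@@H]1[C@H](O)[C@]2(O[Si](CC)(CC)CC)[C@@H](C)COC2=O | intermediate
24 | 2,8,9-tris-O-TES 12-O-TIPS lactone (C7 carbonyl) | C=C[C@H](O[Si](CC)(CC)CC)[C@@]1(C)C=C[C@@H](O[Si](C(C)C)(C(C)C)C(C)C)[C@H](C)[C@@H]1[C@H](O[Si](CC)(CC)CC)[C@]2(O[Si](CC)(CC)CC)[C@@H](C)COC2=O | intermediate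
25 | C7 lactol (anomers) | C=C[C@H](O[Si](CC)(CC)CC)[C@@]1(C)C=C[C@@H](O[Si](C(C)C)(C(C)C)C(C)C)[C@H](C)[C@@H]1[C@H](O[Si](CC)(CC)CC)[C@]2(O[Si](CC)(CC)CC)[C@@H](C)COC2O | intermediate
26 | prop-2-yn-1-ol | C#CCO | starting material
27 | cyclic alkenylmagnesium alkoxide (4-vinyl-1-oxa-2-magnesacyclopent-3-ene) | C=CC1=C[Mg]OC1 | intermediate
28 | (2Z)-2-(chloromethylidene)but-3-en-1-ol | OC/C(C=C)=C\Cl | intermediate
29 | (1Z)-2-(bromomethyl)-1-chlorobuta-1,3-diene | BrC/C(C=C)=C\Cl | intermediate
30 | [2-(chloromethylidene)but-3-enyl]chromium(III) dichloride (geometry fluxional) | Cl[Cr](Cl)CC(C=C)=CCl | intermediate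
31 | seco chlorohydrin diol (6S-Cl, 7R-OH, C19-OH) | C=C[C@H](O[Si](CC)(CC)CC)[C@@]1(C)C=C[C@@H](O[Si](C(C)C)(C(C)C)C(C)C)[C@H](C)[C@@H]1[C@H](O[Si](CC)(CC)CC)[C@](O[Si](CC)(CC)CC)([C@@H](C)CO)[C@@H](O)[C@@H](Cl)C(=C)C=C | intermediate
32 | C19 lactol (anomers) | C=C[C@H](O[Si](CC)(CC)CC)[C@@]1(C)C=C[C@@H](O[Si](C(C)C)(C(C)C)C(C)C)[C@H](C)[C@@H]1[C@H](O[Si](CC)(CC)CC)[C@]2(O[Si](CC)(CC)CC)[C@@H](C)C(O)O[C@H]2[C@@H](Cl)C(=C)C=C | intermediate
33 | silylated seco butanolide | C=C[C@H](O[Si](CC)(CC)CC)[C@@]1(C)C=C[C@@H](O[Si](C(C)C)(C(C)C)C(C)C)[C@H](C)[C@@H]1[C@H](O[Si](CC)(CC)CC)[C@]2(O[Si](CC)(CC)CC)[C@@H](C)C(=O)O[C@H]2[C@@H](Cl)C(=C)C=C | intermediate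
34 | seco 2,8,9-triol, 12-O-TIPS | C=C[C@H](O)[C@@]1(C)C=C[C@@H](O[Si](C(C)C)(C(C)C)C(C)C)[C@H](C)[C@@H]1[C@H](O)[C@]2(O)[C@@H](C)C(=O)O[C@H]2[C@@H](Cl)C(=C)C=C | intermediate
35 | (3Z)-macrocyclic 2,8,9-triol, 12-O-TIPS | C=C1/C=C\[C@H](O)[C@@]2(C)C=C[C@@H](O[Si](C(C)C)(C(C)C)C(C)C)[C@H](C)[C@@H]2[C@H](O)[C@]2(O)[C@@H](C)C(=O)O[C@H]2[C@H]1Cl | intermediate
36 | 2,9-diacetate, 12-O-TIPS | C=C1/C=C\[C@H](OC(C)=O)[C@@]2(C)C=C[C@@H](O[Si](C(C)C)(C(C)C)C(C)C)[C@H](C)[C@@H]2[C@H](OC(C)=O)[C@]2(O)[C@@H](C)C(=O)O[C@H]2[C@H]1Cl | intermediate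
37 | CNP0253247.1 | C=C1/C=C\[C@H](OC(C)=O)[C@@]2(C)C=C[C@@H](O)[C@H](C)[C@@H]2[C@H](OC(C)=O)[C@]2(O)[C@@H](C)C(=O)O[C@H]2[C@H]1Cl | target

Total step count: 26. Longest linear sequence: 22 (steps 1–11, 14–18, 21–26).

Steps most likely to fail

Step 24. The closure may lose out to intermolecular metathesis at the exposed diene terminus, or stop at a kinetically formed E-olefin. The cause would be that ring A has to flip into its less favoured half-chair and the trans-substituted butanolide stiffens the C6–C9 segment before the two vinyl groups can meet. The fallback changes the order of ring formation. It sets out from diol 31, in which C7–C8 still rotates freely, and closes the carbocycle first by diene–ene metathesis to the ten-membered chlorohydrin diol F1. TEMPO/PhI(OAc)2 then builds the butanolide on the preformed ring to give the tris-TES macrocyclic lactone F2. HF·pyridine/pyridine removes the three TES groups, and the material comes back to the route at 35.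

Step 21. The lactol may release its hydroxy-aldehyde form too slowly, so that the allylchromium reagent is consumed by protonation and homocoupling. The free C19 hydroxyl may also disturb the facial bias at C7. The fallback replaces the masked aldehyde by a true one.
- It sets out from lactone 24, which LiAlH4 reduces to the 7,19-diol F3.
- PivCl/pyridine acylates the less hindered C19 hydroxyl (the C7 hydroxyl is neopentyl) to give the C19 monopivalate F4.
- Dess–Martin oxidation gives the free C7 aldehyde F5.
- Chromium chloroallylation with 29 gives the chlorohydrin pivalate F6.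
- DIBAL-H at −78 °C cleaves the pivalate without base, so the chlorohydrin cannot close to an epoxide, and the route is rejoined at 31.

Step 14. Addition of a fully substituted enolate to a doubly flanked aldehyde may be slow and reversible. Retro-aldol cleavage, proton transfer (enolisation of 15 with erosion of C10) or O8-to-O9 silyl migration could then take over. The fallback is a Mukaiyama aldol reaction. It sets out from 19, which LDA/TMSCl converts into the trimethylsilyl ketene acetal F7. This is combined with 15 and BF3·OEt2 in CH2Cl2 at −78 °C. Lewis-acid activation of the aldehyde and irreversible silyl transfer replace the reversible lithium aldolate, and the face anti to the C17 methyl is still the open one. Aqueous work-up returns the route at 21.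

Further compounds
F1 | step 24 | ten-membered (3Z) chlorohydrin diol, O2/O8/O9 TES, O12 TIPS | C=C1/C=C\[C@H](O[Si](CC)(CC)CC)[C@@]2(C)C=C[C@@H](O[Si](C(C)C)(C(C)C)C(C)C)[C@H](C)[C@@H]2[C@H](O[Si](CC)(CC)CC)[C@](O[Si](CC)(CC)CC)([C@@H](C)CO)[C@@H](O)[C@H]1Cl
F2 | step 24 | tris-TES macrocyclic lactone, O12 TIPS | C=C1/C=C\[C@H](O[Si](CC)(CC)CC)[C@@]2(C)C=C[C@@H](O[Si](C(C)C)(C(C)C)C(C)C)[C@H](C)[C@@H]2[C@H](O[Si](CC)(CC)CC)[C@]2(O[Si](CC)(CC)CC)[C@@H](C)C(=O)O[C@H]2[C@H]1Cl
F3 | step 21 | 7,19-diol from reduction of 24 | C=C[C@H](O[Si](CC)(CC)CC)[C@@]1(C)C=C[C@@H](O[Si](C(C)C)(C(C)C)C(C)C)[C@H](C)[C@@H]1[C@H](O[Si](CC)(CC)CC)[C@](O[Si](CC)(CC)CC)([C@@H](C)CO)CO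
F4 | step 21 | C19 monopivalate | C=C[C@H](O[Si](CC)(CC)CC)[C@@]1(C)C=C[C@@H](O[Si](C(C)C)(C(C)C)C(C)C)[C@H](C)[C@@H]1[C@H](O[Si](CC)(CC)CC)[C@](O[Si](CC)(CC)CC)([C@@H](C)COC(=O)C(C)(C)C)CO
F5 | step 21 | free C7 aldehyde, C19 pivalate | C=C[C@H](O[Si](CC)(CC)CC)[C@@]1(C)C=C[C@@H](O[Si](C(C)C)(C(C)C)C(C)C)[C@H](C)[C@@H]1[C@H](O[Si](CC)(CC)CC)[C@](O[Si](CC)(CC)CC)([C@@H](C)COC(=O)C(C)(C)C)C=O
F6 | step 21 | chlorohydrin pivalate (6S-Cl, 7R-OH) | C=C[C@H](O[Si](CC)(CC)CC)[C@@]1(C)C=C[C@@H](O[Si](C(C)C)(C(C)C)C(C)C)[C@H](C)[C@@H]1[C@H](O[Si](CC)(CC)CC)[C@](O[Si](CC)(CC)CC)([C@@H](C)COC(=O)C(C)(C)C)[C@@H](O)[C@@H](Cl)C(=C)C=C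
F7 | step 14 | trimethylsilyl ketene acetal of 19 | C[Si](C)(C)OC1=C(O[Si](CC)(CC)CC)[C@@H](C)CO1
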